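Reckon each flask by one number: how many natural-log steps of X the working catalyst can buy in the time given.

all flasks: G 0.10 M; X 0.100 M; D 50 µM; time 5.0 min
- birch: temperature 0 °C
- alder: temperature 25 °C
- cedar: at 25 °C until 1.0 min, from then on at 0 °C

    G + X + D → G.X + D, rate k1*[G]*[X]*[D]/(1 + ([G]/sat1)) (sat1 = 1.6 mM, k1 = 2.1 × 10⁵ /M²/s, Ea1 = 11.0 kJ/mol)
    Q ⇌ G.X, rate k2*(cs2 - [G.X]) while solid is left; crystals form when [G.X] > cs2 (cs2 = 0.070 M, k2 = 0.90 /s)
    D + G.X → D.G.X (k3 = 0.044 /M/s, Ea3 = 64.0 kJ/mol)
    (constants at 25 °C)

- for G.X the Q are counted in
- as a solid, counted per litre of solution: Q
- all constants are for 25 °C and move with temperature by the activation energies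

* the flask that comes out highest in amount of G.X, in percent of the G charged, or "all alike" when all lie within 1.5 percentage points (birch / alder / cedar / all alike)
* G.X at the end, in percent of the G charged, birch
* G.X at the end, in percent of the G charged, alder
* G.X at the end, in percent of the G charged, cedar

- **Rate of X.** While c(G) stands, as at the start, far above the saturation constant 1.6 mM, the first step runs pseudo-first-order in X. Its rate constant is the constant of that step times the saturation constant times c(D): 0.0168 /s at 25 °C.
- **Temperature.** Cooling to 0 °C slows that step by a factor 1.5 but the poisoning of D by a factor 11, a steeper fall. Taking c(G.X) at its ceiling 0.070 M from the start, D decays at 0.00308 /s when warm and 2.90 × 10⁻⁴ /s when cold. Averaged over 5.0 min, the working share of D is 65.3% warm and 95.8% cold.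
- **The working clock.** Birch gets 3.22 and alder 3.29; this product of the rate constant of X, the time and the working share is the working clock Λ. Cedar, summed over its two stretches, gets 3.08.
- **The gauge.** G and X are charged equal, so integrating the rate law makes Λ equal −ln r, plus the saturation constant over the G left, less the same over the G charged, with r the share left. A rest of 5.00% needs 3.30. By hand, then, each flask ends near 95.0%, and the spread of Λ is worth 0.8 percentage points, less than the margin 1.5 points: all alike, cedar lowest.
- **Time and catalyst.** In this reckoning, with time and temperature held, Λ grows in proportion to the charge of D. With the charges held and c(G.X) kept at its ceiling, the warm clock tends with time to 5.45 and the cold one to 38.6.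
- **Forecast.** The forecast says all alike, with 94.8% for birch, 95.9% for alder and 95.1% for cedar, since “these effects nearly cancel over 5 minutes”.
- **Result.** The flasks give 94.8% in birch, 95.9% in alder and 95.1% in cedar, so all alike. Cedar stands above birch although its clock came out lower. At 1.00 min cedar still holds 90.9% of its D with Q at 0%, against the 83.1% reckoned at the ceiling.
- **What stands in birch.** At 5.00 min in birch the half-life of X by the first step is 1.5 min against 40 min for D by the third step, far shorter. The 5.2% of G left there reads back through the gauge as 3.25, beside Λ of 3.22.
- **A neighbour of birch with 3.0 × 10⁻⁵ M of D.** Λ shrinks with the charge of D to 1.93. With r first taken as exp(−Λ), the saturation terms of the gauge come to 0.0942, less than Λ, and taking them off gives G.X about 84.0%. That flask gives 84.7%.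

The numbers are those of an exercise.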